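**Retrosynthetic overview**
1. Target 30 ⇒ acyclic (Z,Z)-aldehyde/allylic bromide 26. The last flask forms C6–C7, the bond that closes the farnesyl chain to the germacrane ring. It then closes the O6→C12 lactone and frees 8-OH. Ring order: ten-membered carbocycle first, γ-lactone second.
2. 26 ⇒ terminal alkene 24 + methyl 2-(bromomethyl)acrylate 25 (C11–C13, cross-metathesis). C6 comes from CO on a Z-vinyl iodide.
3. The syn C8/C9 pair ⇒ Z-enal 12 + a silyloxyallylborane made from 14. The 9-O-acyl group ⇒ epoxy acid 21.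
4. 12 ⇒ dihydropyranone 9, a throw-away ring (allylation, ring-closing metathesis) that locks 1(10)-Z and carries C3.
5. Z-iodoenal 4 and acid 21 ⇒ one common iodide 3 ⇒ propargyl alcohol 1.

Assumption: the SMILES is taken exactly as drawn, which in germacrane numbering is 1(10)Z,4Z and 3S,6R,7R,8R,9R,2′R,3′R; atom labels C1–C15 below use that numbering.

**Step 1**
Reactants: 1 prop-2-yn-1-ol
Product: 3 (Z)-3-iodo-2-methylprop-2-en-1-ol, via vinylmagnesium chelate 2 (not isolated)
Conditions: MeMgBr (2.5 equiv), CuI (10 mol %), Et2O–THF, −10 °C to rt; then I2, −20 °C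
Reagents that add atoms: methylmagnesium bromide, C[Mg]Br; iodine, [I][I]
Why: Copper-catalysed anti-carbomagnesiation of the propargylic alkoxide puts methyl on the inner carbon and holds magnesium cis to CH2O in a five-membered chelate, so iodinolysis with retention gives only the Z-iodide.

**Step 2**
Reactants: 3 (Z)-3-iodo-2-methylprop-2-en-1-ol
Product: 4 (Z)-3-iodo-2-methylprop-2-enal
Conditions: MnO2 (15 equiv), CH2Cl2, rt, dark
Reagents that add atoms: none
Why: Neutral heterogeneous allylic oxidation with MnO2 stops at the aldehyde and does not isomerise the Z-iodoalkene.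

**Step 3**
Reactants: 4 (Z)-3-iodo-2-methylprop-2-enal; 5 allyltributylstannane; 6 methacryloyl chloride
Product: 8 (1Z,3S)-1-iodo-2-methylhexa-1,5-dien-3-yl 2-methylprop-2-enoate, via tributylstannyl ether 7 (not isolated)
Conditions: (S)-BINOL (20 mol %), Ti(OiPr)4 (10 mol %), 4 Å MS, 5 (1.2 equiv), CH2Cl2, −20 °C, 60 h; then 6 (1.5 equiv), DMAP (10 mol %), 0 °C
Reagents that add atoms: none
Why: Keck asymmetric allylation, in which the (S)-BINOL–titanium Lewis acid exposes the Si face of the enal and sets C3 as S, releases a tin alkoxide that the acid chloride acylates in the same flask.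

**Step 4**
Reactants: 8 (1Z,3S)-1-iodo-2-methylhexa-1,5-dien-3-yl 2-methylprop-2-enoate
Product: 9 (6S)-6-[(1Z)-1-iodoprop-1-en-2-yl]-3-methyl-5,6-dihydro-2H-pyran-2-one
Conditions: second-generation Grubbs catalyst (5 mol %), CH2Cl2 (5 mM), 40 °C
Reagents that add atoms: none
Why: Ring-closing metathesis of the allyl and methacrylate termini gives a six-membered ring that can only hold a cis double bond, which fixes the 1(10)-Z geometry, while the trisubstituted iodoalkene and C3 stay untouched.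

**Step 5**
Reactants: 9 (6S)-6-[(1Z)-1-iodoprop-1-en-2-yl]-3-methyl-5,6-dihydro-2H-pyran-2-one
Product: 11 (2Z,5S,6Z)-5-acetoxy-7-iodo-N-methoxy-N,2,6-trimethylhepta-2,6-dienamide, via chloromagnesium alkoxide 10 (not isolated)
Conditions: Me(MeO)NH·HCl (2 equiv) premixed with iPrMgCl (4 equiv), THF, −20 °C; 9, −20 to 0 °C; then Ac2O (4 equiv), DMAP (10 mol %), 0 °C to rt
Reagents that add atoms: N,O-dimethylhydroxylamine hydrochloride, CNOC.Cl; acetic anhydride, CC(=O)OC(C)=O
Why: Weinreb aminolysis opens the lactone at the acyl carbon without touching C3 or the Z-alkene, and the released magnesium alkoxide is acetylated before it can close the ring again.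

**Step 6**
Reactants: 11 (2Z,5S,6Z)-5-acetoxy-7-iodo-N-methoxy-N,2,6-trimethylhepta-2,6-dienamide
Product: 12 (1Z,3S,5Z)-1-iodo-2,6-dimethyl-7-oxohepta-1,5-dien-3-yl acetate
Conditions: Cp2Zr(H)Cl (1.6 equiv), THF, rt, 20 min; wet silica gel
Reagents that add atoms: none
Why: Amide-to-aldehyde reduction with Cp2Zr(H)Cl stops at a stable zirconated hemiaminal, so the acetate, the vinyl iodide and the trisubstituted alkenes survive and the Z-enal appears only on neutral hydrolysis.

**Step 7**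
Reactants: 13 prop-2-en-1-ol
Product: 14 triethyl(prop-2-enyloxy)silane
Conditions: Et3SiCl (1.05 equiv), imidazole (1.2 equiv), CH2Cl2, 0 °C
Reagents that add atoms: chlorotriethylsilane, CC[Si](Cl)(CC)CC
Why: Standard imidazole-mediated O-silylation.

**Step 8**
Reactants: 12 (1Z,3S,5Z)-1-iodo-2,6-dimethyl-7-oxohepta-1,5-dien-3-yl acetate; 14 triethyl(prop-2-enyloxy)silane
Product: 18 (1Z,3S,5Z,7R,8R)-7-hydroxy-1-iodo-2,6-dimethyl-8-(triethylsilyloxy)deca-1,5,9-trien-3-yl acetate, via silyloxyallyllithium 15 (not isolated), via silyloxyallylborane 16 (not isolated), via borinate ester 17 (not isolated)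
Conditions: 14, s-BuLi, THF, −78 °C; (−)-Ipc2BOMe (from (+)-α-pinene), −78 °C; BF3·OEt2; 12, −78 °C, 4 h; HOCH2CH2NH2, Et2O, rt
Reagents that add atoms: none
Why: This is Brown (Z)-γ-alkoxyallylboration run on the silyl ether instead of the usual acetal ether, in which the closed chair transition state turns the Z-enol ether geometry into the syn C8/C9 pair and the isopinocampheyl groups direct attack to the Si face of 12, giving 8R,9R with O8 already masked and O9 free.

**Step 9**
Reactants: 3 (Z)-3-iodo-2-methylprop-2-en-1-ol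
Product: 19 (Z)-2-methylbut-2-en-1-ol
Conditions: MeMgBr (3 equiv), Pd(PPh3)4 (3 mol %), THF, 0 °C to rt
Reagents that add atoms: methylmagnesium bromide, C[Mg]Br
Why: Kumada–Corriu coupling, in which zerovalent palladium inserts into the C–I bond and couples with retention, replaces iodine by methyl and gives angelyl alcohol as the pure Z isomer.

**Step 10**
Reactants: 19 (Z)-2-methylbut-2-en-1-ol
Product: 20 [(2S,3R)-2,3-dimethyloxiran-2-yl]methanol
Conditions: Ti(OiPr)4 (10 mol %), L-(+)-diethyl tartrate (12 mol %), tBuOOH (2 equiv), 4 Å MS, CH2Cl2, −20 °C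
Reagents that add atoms: tert-butyl hydroperoxide, CC(C)(C)OO
Why: In the Sharpless asymmetric epoxidation the L-(+)-tartrate complex delivers oxygen to the face that gives 2S (as with nerol), and the Z-alkene geometry carries over stereospecifically to 3R.

**Step 11**
Reactants: 20 [(2S,3R)-2,3-dimethyloxiran-2-yl]methanol
Product: 21 (2R,3R)-2,3-dimethyloxirane-2-carboxylic acid
Conditions: RuCl3·xH2O (2 mol %), NaIO4 (3 equiv), MeCN–EtOAc–H2O, 0 °C to rt
Reagents that add atoms: sodium periodate, [Na+].[O-]I(=O)(=O)=O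
Why: Catalytic RuO4 oxidation takes the primary alcohol to the acid without opening the epoxide, and only the descriptor at C2 changes, not its geometry.

**Step 12**
Reactants: 18 (1Z,3S,5Z,7R,8R)-7-hydroxy-1-iodo-2,6-dimethyl-8-(triethylsilyloxy)deca-1,5,9-trien-3-yl acetate; 21 (2R,3R)-2,3-dimethyloxirane-2-carboxylic acid
Product: 23 (1Z,3S,5Z,7R,8R)-3-acetoxy-1-iodo-2,6-dimethyl-8-(triethylsilyloxy)deca-1,5,9-trien-7-yl (2R,3R)-2,3-dimethyloxirane-2-carboxylate, via Yamaguchi mixed anhydride 22 (not isolated)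
Conditions: 21 (1.5 equiv), 2,4,6-Cl3C6H2COCl, Et3N, THF, 0 °C; then 18, DMAP, toluene, rt
Reagents that add atoms: none
Why: Yamaguchi esterification drives acylation of the hindered allylic 9-OH by the α-quaternary acid without touching a stereocentre, and chromatography at this stage removes the minor diastereomers that come from the imperfect ee of steps 3, 8 and 10.

**Step 13**
Reactants: 23 (1Z,3S,5Z,7R,8R)-3-acetoxy-1-iodo-2,6-dimethyl-8-(triethylsilyloxy)deca-1,5,9-trien-7-yl (2R,3R)-2,3-dimethyloxirane-2-carboxylate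
Product: 24 (2Z,4S,6Z,8R,9R)-4-acetoxy-3,7-dimethyl-1-oxo-9-(triethylsilyloxy)undeca-2,6,10-trien-8-yl (2R,3R)-2,3-dimethyloxirane-2-carboxylate
Conditions: Pd(PPh3)4 (5 mol %), CO (3 atm), Bu3SnH (1.1 equiv, slow addition), THF, 50 °C
Reagents that add atoms: carbon monoxide, [C-]#[O+]
Why: In this Stille-type carbonylative formylation the oxidative addition of zerovalent palladium to the vinyl iodide, CO insertion and hydride transfer all proceed with retention, so C6 enters directly as the Z-enal.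

**Step 14**
Reactants: 24 (2Z,4S,6Z,8R,9R)-4-acetoxy-3,7-dimethyl-1-oxo-9-(triethylsilyloxy)undeca-2,6,10-trien-8-yl (2R,3R)-2,3-dimethyloxirane-2-carboxylate; 25 methyl 2-(bromomethyl)prop-2-enoate
Product: 26 methyl (2Z,4R,5R,6Z,9S,10Z)-9-acetoxy-2-(bromomethyl)-5-{[(2R,3R)-2,3-dimethyloxirane-2-carbonyl]oxy}-6,10-dimethyl-12-oxo-4-(triethylsilyloxy)dodeca-2,6,10-trienoate
Conditions: 25 (8 equiv), second-generation Hoveyda–Grubbs catalyst (10 mol % in portions), 2,6-dichloro-1,4-benzoquinone (10 mol %), CH2Cl2, 40 °C, argon sparge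
Reagents that add atoms: none
Why: Olefin cross-metathesis of the only monosubstituted alkene with an excess of a slow-to-dimerise 1,1-disubstituted acrylate installs C11–C13 in one step, the trisubstituted and enal double bonds stay inert, no stereocentre is touched, and the E/Z ratio does not matter because the allylchromium of step 15 equilibrates.

**Step 15**
Reactants: 26 methyl (2Z,4R,5R,6Z,9S,10Z)-9-acetoxy-2-(bromomethyl)-5-{[(2R,3R)-2,3-dimethyloxirane-2-carbonyl]oxy}-6,10-dimethyl-12-oxo-4-(triethylsilyloxy)dodeca-2,6,10-trienoate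
Product: 30 (3aR,4R,5R,6Z,9S,10Z,11aR)-9-acetoxy-4-hydroxy-6,10-dimethyl-3-methylidene-2-oxo-2,3,3a,4,5,8,9,11a-octahydrocyclodeca[b]furan-5-yl (2R,3R)-2,3-dimethyloxirane-2-carboxylate, via allylchromium species 27 (not isolated), via macrocyclic chromium alkoxide 28 (not isolated), via triethylsilyl lactone 29 (not isolated)
Conditions: CrCl2 (15 equiv), THF–DMF 10:1, 26 added by syringe pump over 12 h (final 1 mM), 25 to 45 °C; then AcOH–H2O 3:1 added, rt, 6 h
Reagents that add atoms: none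
Why: In this intramolecular Nozaki–Hiyama allylation followed by lactonisation, divalent chromium turns the bromide into a configurationally labile allylchromium that adds through its γ-carbon C7 to the enal in a chair transition state with C5 and C8 equatorial (anti addition, hence trans C6/C7) and with the C8–OSiEt3 bond anti to the forming bond (Felkin–Anh control), an arrangement that also points every substituent out of the nascent ring and so gives 6R,7R, after which the substitution-inert trivalent chromium alkoxide on O6, the only free oxygen nucleophile, displaces methoxide to close the γ-lactone and aqueous acetic acid removes the silyl group.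

**Compound list**
1 | prop-2-yn-1-ol | C#CCO | starting material
2 | bromomagnesium (Z)-3-(bromomagnesio)-2-methylprop-2-en-1-olate (vinylmagnesium chelate) | Br[Mg]/C=C(/C)CO[Mg]Br | intermediate
3 | (Z)-3-iodo-2-methylprop-2-en-1-ol | I/C=C(/C)CO | intermediate
4 | (Z)-3-iodo-2-methylprop-2-enal | I/C=C(/C)C=O | intermediate
5 | allyltributylstannane | C=CC[Sn](CCCC)(CCCC)CCCC | starting material
6 | methacryloyl chloride | C=C(C)C(=O)Cl | starting material
7 | tributylstannyl ether of (1Z,3S)-1-iodo-2-methylhexa-1,5-dien-3-ol | I/C=C(/C)[C@@H](O[Sn](CCCC)(CCCC)CCCC)CC=C | intermediate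
8 | (1Z,3S)-1-iodo-2-methylhexa-1,5-dien-3-yl 2-methylprop-2-enoate | I/C=C(/C)[C@@H](OC(=O)C(C)=C)CC=C | intermediate
9 | (6S)-6-[(1Z)-1-iodoprop-1-en-2-yl]-3-methyl-5,6-dihydro-2H-pyran-2-one | I/C=C(/C)[C@@H]1CC=C(C)C(=O)O1 | intermediate
10 | chloromagnesium alkoxide of (2Z,5S,6Z)-5-hydroxy-7-iodo-N-methoxy-N,2,6-trimethylhepta-2,6-dienamide | I/C=C(/C)[C@@H](O[Mg]Cl)C/C=C(/C)C(=O)N(C)OC | intermediate
11 | (2Z,5S,6Z)-5-acetoxy-7-iodo-N-methoxy-N,2,6-trimethylhepta-2,6-dienamide | I/C=C(/C)[C@@H](OC(C)=O)C/C=C(/C)C(=O)N(C)OC | intermediate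
12 | (1Z,3S,5Z)-1-iodo-2,6-dimethyl-7-oxohepta-1,5-dien-3-yl acetate | I/C=C(/C)[C@@H](OC(C)=O)C/C=C(/C)C=O | intermediate
13 | prop-2-en-1-ol | C=CCO | starting material
14 | triethyl(prop-2-enyloxy)silane | C=CCO[Si](CC)(CC)CC | intermediate
15 | (Z)-3-(triethylsilyloxy)allyllithium | [Li]C/C=C\O[Si](CC)(CC)CC | intermediate
16 | [(Z)-3-(triethylsilyloxy)allyl]diisopinocampheylborane (Ipc from (+)-α-pinene) | CC[Si](CC)(CC)O/C=C\CB([C@@H]1C[C@@H]2C[C@H]([C@H]1C)C2(C)C)[C@@H]1C[C@@H]2C[C@H]([C@H]1C)C2(C)C | intermediate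
17 | diisopinocampheylborinate ester of 18 | I/C=C(/C)[C@@H](OC(C)=O)C/C=C(/C)[C@@H](OB([C@@H]1C[C@@H]2C[C@H]([C@H]1C)C2(C)C)[C@@H]1C[C@@H]2C[C@H]([C@H]1C)C2(C)C)[C@H](O[Si](CC)(CC)CC)C=C | intermediate
18 | (1Z,3S,5Z,7R,8R)-7-hydroxy-1-iodo-2,6-dimethyl-8-(triethylsilyloxy)deca-1,5,9-trien-3-yl acetate | I/C=C(/C)[C@@H](OC(C)=O)C/C=C(/C)[C@@H](O)[C@H](O[Si](CC)(CC)CC)C=C | intermediate
19 | (Z)-2-methylbut-2-en-1-ol | C/C=C(/C)CO | intermediate
20 | [(2S,3R)-2,3-dimethyloxiran-2-yl]methanol | OC[C@]1(C)O[C@@H]1C | intermediate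
21 | (2R,3R)-2,3-dimethyloxirane-2-carboxylic acid | OC(=O)[C@]1(C)O[C@@H]1C | intermediate
22 | (2R,3R)-2,3-dimethyloxirane-2-carboxylic 2,4,6-trichlorobenzoic anhydride | O=C(OC(=O)[C@]1(C)O[C@@H]1C)c1c(Cl)cc(Cl)cc1Cl | intermediate
23 | (1Z,3S,5Z,7R,8R)-3-acetoxy-1-iodo-2,6-dimethyl-8-(triethylsilyloxy)deca-1,5,9-trien-7-yl (2R,3R)-2,3-dimethyloxirane-2-carboxylate | I/C=C(/C)[C@@H](OC(C)=O)C/C=C(/C)[C@@H](OC(=O)[C@]1(C)O[C@@H]1C)[C@H](O[Si](CC)(CC)CC)C=C | intermediate
24 | (2Z,4S,6Z,8R,9R)-4-acetoxy-3,7-dimethyl-1-oxo-9-(triethylsilyloxy)undeca-2,6,10-trien-8-yl (2R,3R)-2,3-dimethyloxirane-2-carboxylate | O=C/C=C(/C)[C@@H](OC(C)=O)C/C=C(/C)[C@@H](OC(=O)[C@]1(C)O[C@@H]1C)[C@H](O[Si](CC)(CC)CC)C=C | intermediate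
25 | methyl 2-(bromomethyl)prop-2-enoate | C=C(CBr)C(=O)OC | starting material
26 | methyl (2Z,4R,5R,6Z,9S,10Z)-9-acetoxy-2-(bromomethyl)-5-{[(2R,3R)-2,3-dimethyloxirane-2-carbonyl]oxy}-6,10-dimethyl-12-oxo-4-(triethylsilyloxy)dodeca-2,6,10-trienoate | O=C/C=C(/C)[C@@H](OC(C)=O)C/C=C(/C)[C@@H](OC(=O)[C@]1(C)O[C@@H]1C)[C@H](O[Si](CC)(CC)CC)/C=C(/C(=O)OC)CBr | intermediate
27 | allylchromium dichloride derived from 26 (CH2Br replaced by CH2CrCl2, E/Z-labile) | O=C/C=C(/C)[C@@H](OC(C)=O)C/C=C(/C)[C@@H](OC(=O)[C@]1(C)O[C@@H]1C)[C@H](O[Si](CC)(CC)CC)/C=C(/C(=O)OC)C[Cr](Cl)Cl | intermediate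
28 | ten-membered carbocycle carrying 6-O-CrCl2, a 7-[1-(methoxycarbonyl)vinyl] group, 8-OSiEt3, the 9-O-epoxyangelate and 3-OAc (3S,6R,7R,8R,9R) | C=C(C(=O)OC)[C@H]1[C@H](O[Cr](Cl)Cl)/C=C(/C)[C@@H](OC(C)=O)C/C=C(/C)[C@@H](OC(=O)[C@]2(C)O[C@@H]2C)[C@@H]1O[Si](CC)(CC)CC | intermediate
29 | 8-O-triethylsilyl ether of 30 | C=C1C(=O)O[C@@H]2/C=C(/C)[C@@H](OC(C)=O)C/C=C(/C)[C@@H](OC(=O)[C@]3(C)O[C@@H]3C)[C@H](O[Si](CC)(CC)CC)[C@@H]12 | intermediate
30 | (3aR,4R,5R,6Z,9S,10Z,11aR)-9-acetoxy-4-hydroxy-6,10-dimethyl-3-methylidene-2-oxo-2,3,3a,4,5,8,9,11a-octahydrocyclodeca[b]furan-5-yl (2R,3R)-2,3-dimethyloxirane-2-carboxylate | C=C1C(=O)O[C@@H]2/C=C(/C)[C@@H](OC(C)=O)C/C=C(/C)[C@@H](OC(=O)[C@]3(C)O[C@@H]3C)[C@H](O)[C@@H]12 | target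

**Count and risks**

Total step count: 15. Longest linear sequence: 11 (steps 1, 2, 3, 4, 5, 6, 8, 12, 13, 14, 15).

**Step 15 (ring closure).** The risks are oligomerisation, 1,4-elimination of the silyloxy group from the allylmetal, and the wrong C6/C7 diastereomer.
- The fallback sets out from 24 and comes back at 29. It generates the nucleophile by umpolung of a π-allylpalladium instead of by reduction of a bromide.
- Cross-metathesis of 24 with methyl 2-(acetoxymethyl)acrylate gives the allylic acetate F1.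
- Zerovalent palladium (Pd(PPh3)4) ionises only this unhindered acrylate-type acetate.
- Monovalent indium (InI) reduces the π-allyl complex to an equilibrating allylindium, which closes C6–C7 at high dilution and lactonises to 29.
- 29 is then desilylated with aqueous acetic acid as before.

**Step 14 (cross-metathesis next to a branched silyloxy carbon).** The fallback sets out from 24 and comes back at 26. It builds the acrylate unit by carbonyl addition.
- OsO4/NMO followed by NaIO4, applied to the only monosubstituted alkene, gives the dialdehyde F2.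
- iBu2Al–C(=CH2)CO2Me (from methyl propiolate and iBu2AlH/HMPA) adds to the more electrophilic α-silyloxy aldehyde to give the Baylis–Hillman-type alcohol F3.
- CBr4/PPh3 converts F3 with allylic transposition into 26.

**Step 13 (formylation).** Pd/Bu3SnH may attack the allylic esters or simply reduce the iodide. The fallback sets out from 23 and comes back at 24. It replaces carbonylation by coupling and oxidation.
- Stille coupling of 23 with Bu3SnCH2OH (Pd(PPh3)4, LiCl) gives the Z-allylic alcohol F4.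
- MnO2 oxidises F4 to 24.

**Further compounds**
F1 | step 15 | methyl (2E,4R,5R,6Z,9S,10Z)-9-acetoxy-2-(acetoxymethyl)-5-{[(2R,3R)-2,3-dimethyloxirane-2-carbonyl]oxy}-6,10-dimethyl-12-oxo-4-(triethylsilyloxy)dodeca-2,6,10-trienoate | O=C/C=C(/C)[C@@H](OC(C)=O)C/C=C(/C)[C@@H](OC(=O)[C@]1(C)O[C@@H]1C)[C@H](O[Si](CC)(CC)CC)/C=C(/C(=O)OC)COC(C)=O
F2 | step 14 | dialdehyde from 24 (terminal CH=CH2 cleaved to CHO, all other groups and stereocentres as in 24) | O=C/C=C(/C)[C@@H](OC(C)=O)C/C=C(/C)[C@@H](OC(=O)[C@]1(C)O[C@@H]1C)[C@H](O[Si](CC)(CC)CC)C=O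
F3 | step 14 | methyl 2-methylidene-3-hydroxy ester from F2 (Baylis–Hillman-type alcohol, epimers at the new carbinol carbon) | O=C/C=C(/C)[C@@H](OC(C)=O)C/C=C(/C)[C@@H](OC(=O)[C@]1(C)O[C@@H]1C)[C@H](O[Si](CC)(CC)CC)C(O)C(=C)C(=O)OC
F4 | step 13 | (2Z,4S,6Z,8R,9R)-4-acetoxy-1-hydroxy-3,7-dimethyl-9-(triethylsilyloxy)undeca-2,6,10-trien-8-yl (2R,3R)-2,3-dimethyloxirane-2-carboxylate | OC/C=C(/C)[C@@H](OC(C)=O)C/C=C(/C)[C@@H](OC(=O)[C@]1(C)O[C@@H]1C)[C@H](O[Si](CC)(CC)CC)C=C
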